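**The problem**

Target 17 is a cyclohept-2-en-1-one (ring atoms C1 to C7: C1 the carbonyl, C2 carrying CH2OH, C2=C3, C4 a methylene) whose other three ring atoms are contiguous stereocentres, all S: the all-carbon quaternary C5 (methyl and 4-hydroxy-4-methylpentyl), C6 (the (E)-2-acyloxyvinyl group, cis to the C5 methyl) and C7 (acetonyl, trans to the C6 group). The hard bond is C5–C6: the two exocyclic groups on C5 are a methyl and a primary alkyl chain of nearly the same size, so a reagent adding to C6 beside a finished C5 (or the reverse) has no face to prefer, and the C5/C6 relation must come from a stereospecific event in which it follows from alkene geometry. C7 is α to C1 and epimerisable; it can be set trans to C6 by enolate alkylation, but only if the C1=C7 enolate can be made in the presence of the more acidic C2 position. The ring is seven-membered, so its closure should not be left to an entropically poor cyclisation. The functional groups are fragile: the (E)-enol ester is an acyl donor that survives neither amines, alkoxides nor hydrides and must be made last with control of geometry; the C1 ketone and the acetonyl ketone form a 1,4-diketone that cyclises with base; the 2-(hydroxymethyl)enone and the aldehyde oxidation level hidden in the enol ester restrict redox chemistry. The feature that opens the problem is the position of the C5–C6 bond: it lies opposite C2, whose two neighbours are the oxygen-bearing C1 and the sp2 carbon C3. If C2=C3 is moved to C3=C4 and the C1 ketone is written as its C1=C7 enolate, the ring is a cyclohepta-1,4-dien-1-olate, the [3,3] product of a cis-1,2-dialkenylcyclopropan-1-ol whose three-membered ring is C1–C2–C3 and whose alkene termini are C6 and C5.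

**Retrosynthesis**

17 to 15: the O–C(vinyl) bond of the enol ester is cut last, to the (E)-alkenylboronate 15 and the carboxylic acid partner. Acylating an aldehyde enolate instead would give E/Z mixtures and expose the diketone to base; a boron-bearing (E)-alkene fixes the geometry beforehand. The forward reaction must form a C(sp2)–O bond with retention under non-nucleophilic conditions.

15 to 14: the CH=CH(B) double bond is cut to aldehyde 14 and a one-carbon boron reagent. Cross-metathesis of a C6 vinyl group was the neighbouring cut, but a pentadienoate carrying that vinyl group would compete with the diene partner in step 3. The forward reaction must be (E)-selective and must choose the aldehyde over two ketones.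

14 to 13: no skeletal bond is cut. The acetonyl ketone, the aldehyde and the tertiary alcohol are traced back to an enol ether, a dimethyl acetal and a silyl ether, three groups that fall in one acidic operation.

13 to 11: the C2–CH2OH bond is cut (a C1 electrophile) and C2=C3 is moved to C3=C4 via the conjugated enone 12. Carrying the hydroxymethyl carbon through the key step would need a 1-substituted diene, which does not undergo alkene exchange on titanium. The forward reaction is base-mediated conjugation followed by α-hydroxymethylation of the enone.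

11 to 9 (key): the C7–CH2 bond is cut back to the C1=C7 enolate 10, and in 10 the C5–C6 bond is cut while C1–C3 is re-formed. This leads to cyclopropanol 9, which has two stereocentres instead of three, no seven-membered ring and no quaternary centre. The forward reaction must be concerted, so that the (E)/(Z) geometries and the cyclopropane configuration are translated into C5 and C6, and must deliver the enolate regiospecifically.

9 to 7 + 8: the C1–C2 and C1–C3 bonds are cut. C1 is the ester carbon of the bought enoate 8, and C2/C3 are the terminal vinyl group of diene 7. The forward reaction (titanium-mediated cyclopropanation of an ester with an alkene) must join the two cis and must select one face of the alkene; this is the only step at which absolute configuration enters.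

7 to 2 + 3 + 4: the C3–C4 bond (sp2–sp2 coupling with bromoethene 4) and the bond between C5 and the chain (addition of the chain across propyne 3) are cut. syn-Carbometalation fixes the (Z) geometry that later becomes the C5 configuration. Bromide 2 is the silyl ether of bromo alcohol 1.

**Roads not taken**

Alternative 1: the most obvious cut removes the C6 and C7 side chains from a cyclohepta-2,6-dienone A1 that already holds C5. The forward key step is conjugate addition of a vinyl nucleophile to C6 and trapping of the enolate at C7 with an acetonyl equivalent. A1 is accessible by the well-established rhodium-catalysed (4+3) reaction of a vinyldiazoacetate with a diene, followed by redox adjustment. The plan fails on structure: the face of C6 would have to be chosen by the adjacent quaternary C5, whose methyl and CH2R groups offer no steric basis for selection, and the second enone (C2=C3) competes as acceptor. The chosen plan makes C5–C6 in a pericyclic step where the relation follows from alkene geometry.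

Alternative 2: the same C5–C6 [3,3] bond can be formed from a rhodium vinylcarbenoid: cyclopropanation of 7 with a 4-substituted vinyldiazoacetate under Rh2(R-DOSP)4, then Cope rearrangement to diene ester A2. Its strength is enantiocontrol by a well-behaved catalyst. Its weakness is that the carbenoid needs an acceptor, so an ester sits on C1 where the target has the ketone oxygen. A2 would need conjugate addition at C7 and then oxidative excision of the ester carbon (α-hydroxylation, reduction, glycol cleavage), several operations for what the alkoxide of 9 delivers in the key step itself.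

Alternative 3: an Ireland–Claisen ring contraction of the seven-membered lactone A3 would form C5–C6 and the carbocycle through a boat [3,3] shift. The lactone would come from a catalytic asymmetric aldol-type addition, esterification and ring-closing metathesis with a second-generation Grubbs catalyst, and its single carbinol centre would control absolute configuration. The run-up is longer, the C6 substituent arrives as a carboxyl group that needs redox and one-carbon adjustment, and no C1=C7 enolate is produced, so C7 must be alkylated later through protected intermediates. The estimate is about twice the step count of the chosen plan.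

Key step: step 4

Assumption: the sense of induction of the titanium TADDOLate in step 3 cannot be derived from precedent, so the (R,R) ligand written there stands for whichever enantiomer delivers (1R,2R)-9; compounds 1 and 8 and the reagents 3-bromo-2-methoxyprop-1-ene and 2-(dichloromethyl)-4,4,5,5-tetramethyl-1,3,2-dioxaborolane are taken as purchasable.

Step 1
Reactants: 1 5-bromo-2-methylpentan-2-ol
Product: 2 [(5-bromo-2-methylpentan-2-yl)oxy]triethylsilane
Conditions: Et3SiOTf, 2,6-lutidine, CH2Cl2, 0 °C
Reagents that add atoms: triethylsilyl trifluoromethanesulfonate, CC[Si](CC)(CC)OS(=O)(=O)C(F)(F)F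
Why: Silylation of a tertiary alcohol with a silyl triflate is routine; the ether allows Grignard formation in step 2, keeps the alkoxide out of steps 3 and 4 and falls in the acid step 6.

Step 2
Reactants: 2 [(5-bromo-2-methylpentan-2-yl)oxy]triethylsilane; 3 propyne; 4 bromoethene
Product: 7 triethyl{[(6Z)-2,6-dimethylnona-6,8-dien-2-yl]oxy}silane, via Grignard reagent 5 (not isolated), via alkenylcopper reagent 6 (not isolated)
Conditions: Mg, Et2O, rt; CuBr·SMe2, Et2O/Me2S, −45 °C; 3, −25 °C; then 4, ZnBr2 (additive), Pd(PPh3)4 (5 mol %), THF, −20 °C to rt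
Reagents that add atoms: none
Why: syn-Carbocupration of propyne by the alkylcopper reagent places the chain and copper on the same side of the new double bond, and palladium-catalysed cross-coupling (Negishi type) with bromoethene retains that geometry, so the chain ends cis to the vinyl group; this (Z) geometry is what later places the methyl group of C5 cis to the C6 substituent.

Step 3
Reactants: 7 triethyl{[(6Z)-2,6-dimethylnona-6,8-dien-2-yl]oxy}silane; 8 methyl (2E)-4,4-dimethoxybut-2-enoate
Product: 9 (1R,2R)-1-[(1E)-3,3-dimethoxyprop-1-en-1-yl]-2-[(1Z)-2,6-dimethyl-6-(triethylsilyloxy)hept-1-en-1-yl]cyclopropan-1-ol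
Conditions: Ti(OiPr)2[(R,R)-TADDOLate] (1.2 equiv), c-C5H9MgCl (2.4 equiv, slow addition), THF, −30 to 0 °C; cold aqueous work-up, chromatography at 0 °C
Reagents that add atoms: none
Why: Proposed new method: enantioselective alkene-exchange Kulinkovich cyclopropanation on a stoichiometric chiral titanium diolate; c-C5H9MgCl converts the tetravalent titanium diolate into the titanacyclopropane of cyclopentene, which exchanges its alkene for the only unhindered double bond of 7 (the terminal vinyl group), the C2-symmetric diolate deciding which face is bound; insertion of the ester carbonyl of 8 into the Ti–CH2 bond and ring contraction give the cyclopropanol with the two alkenyl groups cis, as in the achiral reaction, and set C1 and C2; the closest known reaction types are the Kulinkovich reaction of simple esters mediated by titanium TADDOLates and the achiral alkene-exchange variant that gives cis-2-alkenylcyclopropanols from 1,3-dienes.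

Step 4
Reactants: 9 (1R,2R)-1-[(1E)-3,3-dimethoxyprop-1-en-1-yl]-2-[(1Z)-2,6-dimethyl-6-(triethylsilyloxy)hept-1-en-1-yl]cyclopropan-1-ol
Product: 11 (5S,6S,7S)-6-(dimethoxymethyl)-7-(2-methoxyprop-2-en-1-yl)-5-methyl-5-[4-methyl-4-(triethylsilyloxy)pentyl]cyclohept-3-en-1-one, via lithium enolate 10 (not isolated)
Conditions: LiN(SiMe3)2, THF, −78 to 40 °C; then DMPU, 3-bromo-2-methoxyprop-1-ene, −78 to 0 °C
Reagents that add atoms: 3-bromo-2-methoxyprop-1-ene, COC(=C)CBr
Why: LiN(SiMe3)2 gives the lithium alkoxide of 9, and the two cis alkenyl groups together with the strained C1–C3 bond undergo a concerted [3,3] shift to the dienolate 10 (oxy-Cope rearrangement of a cis-1,2-dialkenylcyclopropanol, a formal (4+3) annulation driven by release of ring strain and by enolate formation). The seven-membered ring is closed not by a cyclisation but by formation of the C5–C6 σ bond between the two alkene termini inside the boat transition state that the three-membered ring enforces, while C1–C3 breaks. In this boat the groups trans to the ring on each terminus (CH(OMe)2 on C6, CH3 on C5) become cis across the new bond and the chain, cis to the ring on C5, becomes trans to them, so the C5/C6 relation follows from the (E) and (Z) geometries of 9 and not from the size of the groups on C5. The absolute configuration of both centres is relayed from C1 and C2 of (1R,2R)-9, which lose their stereogenicity in the event. The enolate is born regiospecifically as C1=C7, away from the more acidic C2, and is alkylated in the same flask by 3-bromo-2-methoxyprop-1-ene from the face opposite the C6 substituent, which sets C7 trans to C6. The step needs a concerted instead of a ring-opening (homoenolate) pathway and C-alkylation without enolate equilibration; the cis geometry, the lithium counter-ion, the low temperature and the reactive allylic bromide secure both. The closest known reactions are the oxy-Cope ring expansion of cis-1,2-dialkenylcyclopropanols to cyclohept-3-enones and tandem oxy-Cope/enolate alkylation.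

Step 5
Reactants: 11 (5S,6S,7S)-6-(dimethoxymethyl)-7-(2-methoxyprop-2-en-1-yl)-5-methyl-5-[4-methyl-4-(triethylsilyloxy)pentyl]cyclohept-3-en-1-one
Product: 13 (5S,6S,7S)-6-(dimethoxymethyl)-2-(hydroxymethyl)-7-(2-methoxyprop-2-en-1-yl)-5-methyl-5-[4-methyl-4-(triethylsilyloxy)pentyl]cyclohept-2-en-1-one, via conjugated enone 12 (not isolated)
Conditions: DBU (cat.), CH2Cl2, rt; then aq. CH2O, imidazole, THF/H2O, rt
Reagents that add atoms: formaldehyde, C=O
Why: DBU equilibrates the 3-enone with the 2-enone 12, and the Morita–Baylis–Hillman reaction with formaldehyde removes 12 from the equilibrium as the more substituted enone 13; both ketone and aldehyde equivalents of the side chains are masked and base-stable, and no new stereocentre is formed.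

Step 6
Reactants: 13 (5S,6S,7S)-6-(dimethoxymethyl)-2-(hydroxymethyl)-7-(2-methoxyprop-2-en-1-yl)-5-methyl-5-[4-methyl-4-(triethylsilyloxy)pentyl]cyclohept-2-en-1-one
Product: 14 (1S,2S,7S)-5-(hydroxymethyl)-2-(4-hydroxy-4-methylpentyl)-2-methyl-6-oxo-7-(2-oxopropyl)cyclohept-4-ene-1-carbaldehyde
Conditions: 1 M HCl, THF, 0 °C to rt; product used at once
Reagents that add atoms: water, O
Why: Dilute aqueous acid hydrolyses the enol ether to the methyl ketone, the dimethyl acetal to the aldehyde and the tertiary silyl ether to the alcohol in one operation; the stereocentres are not touched as long as the time in acid is kept short.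

Step 7
Reactants: 14 (1S,2S,7S)-5-(hydroxymethyl)-2-(4-hydroxy-4-methylpentyl)-2-methyl-6-oxo-7-(2-oxopropyl)cyclohept-4-ene-1-carbaldehyde
Product: 15 (5S,6S,7S)-2-(hydroxymethyl)-5-(4-hydroxy-4-methylpentyl)-5-methyl-7-(2-oxopropyl)-6-[(E)-2-(4,4,5,5-tetramethyl-1,3,2-dioxaborolan-2-yl)ethenyl]cyclohept-2-en-1-one
Conditions: Cl2CHB(pin), CrCl2 (excess), LiI, THF, rt
Reagents that add atoms: 2-(dichloromethyl)-4,4,5,5-tetramethyl-1,3,2-dioxaborolane, ClC(Cl)B1OC(C)(C)C(C)(C)O1
Why: The Takai–Utimoto-type chromium-mediated olefination with a geminal dihalomethylboronate is (E)-selective, non-basic (no epimerisation at C6) and selective for the aldehyde over both ketones; the excess reagent allows for the two free hydroxyl groups.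

Step 8
Reactants: 15 (5S,6S,7S)-2-(hydroxymethyl)-5-(4-hydroxy-4-methylpentyl)-5-methyl-7-(2-oxopropyl)-6-[(E)-2-(4,4,5,5-tetramethyl-1,3,2-dioxaborolan-2-yl)ethenyl]cyclohept-2-en-1-one
Product: 17 (1E)-2-[(1S,2S,7S)-5-(hydroxymethyl)-2-(4-hydroxy-4-methylpentyl)-2-methyl-6-oxo-7-(2-oxopropyl)cyclohept-4-en-1-yl]ethenyl 3-methylbut-2-enoate, via potassium trifluoroborate 16 (not isolated)
Conditions: KHF2, MeOH/H2O, rt; then 3-methylbut-2-enoic acid, CuBr (10 mol %), DMAP, 4 Å molecular sieves, O2 (1 atm), CH2Cl2, 40 °C
Reagents that add atoms: 3-methylbut-2-enoic acid, CC(C)=CC(=O)O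
Why: The boronate is converted into the trifluoroborate, and copper-catalysed oxidative coupling (Chan–Lam type) of the alkenylborate with the carboxylic acid forms the C(sp2)–O bond with retention of the (E) geometry; the acyl-donor enol ester appears only in the last step and sees no strong nucleophile.

**Compound list**

1 | 5-bromo-2-methylpentan-2-ol | CC(C)(O)CCCBr | starting material
2 | [(5-bromo-2-methylpentan-2-yl)oxy]triethylsilane | CC[Si](CC)(CC)OC(C)(C)CCCBr | intermediate
3 | propyne | CC#C | starting material
4 | bromoethene | C=CBr | starting material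
5 | [4-methyl-4-(triethylsilyloxy)pentyl]magnesium bromide | CC[Si](CC)(CC)OC(C)(C)CCC[Mg]Br | intermediate
6 | [(1Z)-2,6-dimethyl-6-(triethylsilyloxy)hept-1-en-1-yl]copper (MgBr2 complex) | CC[Si](CC)(CC)OC(C)(C)CCC/C(C)=C\[Cu] | intermediate
7 | triethyl{[(6Z)-2,6-dimethylnona-6,8-dien-2-yl]oxy}silane | C=C/C=C(/C)CCCC(C)(C)O[Si](CC)(CC)CC | intermediate
8 | methyl (2E)-4,4-dimethoxybut-2-enoate | COC(=O)/C=C/C(OC)OC | starting material
9 | (1R,2R)-1-[(1E)-3,3-dimethoxyprop-1-en-1-yl]-2-[(1Z)-2,6-dimethyl-6-(triethylsilyloxy)hept-1-en-1-yl]cyclopropan-1-ol | O[C@@]1(/C=C/C(OC)OC)C[C@@H]1/C=C(/C)CCCC(C)(C)O[Si](CC)(CC)CC | intermediate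
10 | lithium (3S,4S)-3-(dimethoxymethyl)-4-methyl-4-[4-methyl-4-(triethylsilyloxy)pentyl]cyclohepta-1,5-dien-1-olate | [Li]OC1=C[C@H](C(OC)OC)[C@@](C)(CCCC(C)(C)O[Si](CC)(CC)CC)C=CC1 | intermediate
11 | (5S,6S,7S)-6-(dimethoxymethyl)-7-(2-methoxyprop-2-en-1-yl)-5-methyl-5-[4-methyl-4-(triethylsilyloxy)pentyl]cyclohept-3-en-1-one | COC(=C)C[C@@H]1C(=O)CC=C[C@](C)(CCCC(C)(C)O[Si](CC)(CC)CC)[C@H]1C(OC)OC | intermediate
12 | (5S,6S,7S)-6-(dimethoxymethyl)-7-(2-methoxyprop-2-en-1-yl)-5-methyl-5-[4-methyl-4-(triethylsilyloxy)pentyl]cyclohept-2-en-1-one | COC(=C)C[C@@H]1C(=O)C=CC[C@](C)(CCCC(C)(C)O[Si](CC)(CC)CC)[C@H]1C(OC)OC | intermediate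
13 | (5S,6S,7S)-6-(dimethoxymethyl)-2-(hydroxymethyl)-7-(2-methoxyprop-2-en-1-yl)-5-methyl-5-[4-methyl-4-(triethylsilyloxy)pentyl]cyclohept-2-en-1-one | COC(=C)C[C@@H]1C(=O)C(CO)=CC[C@](C)(CCCC(C)(C)O[Si](CC)(CC)CC)[C@H]1C(OC)OC | intermediate
14 | (1S,2S,7S)-5-(hydroxymethyl)-2-(4-hydroxy-4-methylpentyl)-2-methyl-6-oxo-7-(2-oxopropyl)cyclohept-4-ene-1-carbaldehyde | CC(=O)C[C@@H]1C(=O)C(CO)=CC[C@](C)(CCCC(C)(C)O)[C@H]1C=O | intermediate
15 | (5S,6S,7S)-2-(hydroxymethyl)-5-(4-hydroxy-4-methylpentyl)-5-methyl-7-(2-oxopropyl)-6-[(E)-2-(4,4,5,5-tetramethyl-1,3,2-dioxaborolan-2-yl)ethenyl]cyclohept-2-en-1-one | CC(=O)C[C@@H]1C(=O)C(CO)=CC[C@](C)(CCCC(C)(C)O)[C@H]1/C=C/B2OC(C)(C)C(C)(C)O2 | intermediate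
16 | potassium trifluoro{(E)-2-[(1S,2S,7S)-5-(hydroxymethyl)-2-(4-hydroxy-4-methylpentyl)-2-methyl-6-oxo-7-(2-oxopropyl)cyclohept-4-en-1-yl]ethenyl}borate | CC(=O)C[C@@H]1C(=O)C(CO)=CC[C@](C)(CCCC(C)(C)O)[C@H]1/C=C/[B-](F)(F)F.[K+] | intermediate
17 | (1E)-2-[(1S,2S,7S)-5-(hydroxymethyl)-2-(4-hydroxy-4-methylpentyl)-2-methyl-6-oxo-7-(2-oxopropyl)cyclohept-4-en-1-yl]ethenyl 3-methylbut-2-enoate (CNP0359016.1) | CC(=O)C[C@@H]1C(=O)C(CO)=CC[C@](C)(CCCC(C)(C)O)[C@H]1/C=C/OC(=O)C=C(C)C | target

**Step count and risk**

Total step count: 8. Longest linear sequence: 8 steps from 1 (3, 4 and 8 are bought).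

Least certain steps:

Step 3 (Proposed new method). The most likely failure is insufficient discrimination between the two faces of the terminal alkene on titanium, made worse by achiral ate complexes formed with excess Grignard reagent, so that enantiomeric purity is eroded. Attack of the low-valent titanium species on the conjugated double bond of 8 is the second risk. Fallback (auxiliary and diastereomer separation, known chemistry), setting out from 7 and 8 and returning at 14: 8 is transacetalised with (2R,3R)-butane-2,3-diol (pyridinium tosylate, benzene) to methyl (2E)-3-[(4R,5R)-4,5-dimethyl-1,3-dioxolan-2-yl]prop-2-enoate F1. The ordinary achiral reaction (ClTi(OiPr)3, c-C5H9MgCl) with 7 gives the cis cyclopropanol (1R,2R)-1-{(1E)-2-[(4R,5R)-4,5-dimethyl-1,3-dioxolan-2-yl]ethenyl}-2-[(1Z)-2,6-dimethyl-6-(triethylsilyloxy)hept-1-en-1-yl]cyclopropan-1-ol F2 as one of a pair of diastereomers. The pair is taken through the conditions of step 4, and the ketone (5S,6S,7S)-6-[(4R,5R)-4,5-dimethyl-1,3-dioxolan-2-yl]-7-(2-methoxyprop-2-en-1-yl)-5-methyl-5-[4-methyl-4-(triethylsilyloxy)pentyl]cyclohept-3-en-1-one F3 is separated from its diastereomer by chromatography. The conditions of step 5 give the hydroxymethyl enone (5S,6S,7S)-6-[(4R,5R)-4,5-dimethyl-1,3-dioxolan-2-yl]-2-(hydroxymethyl)-7-(2-methoxyprop-2-en-1-yl)-5-methyl-5-[4-methyl-4-(triethylsilyloxy)pentyl]cyclohept-2-en-1-one F4, and aqueous acid as in step 6 removes the dioxolane as well and gives 14.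

Step 4 (key step). The lithium cyclopropanolate may open to a β-keto allyl anion before it rearranges, which would erase both the C5/C6 relation and the enantiomeric purity. The neutral alcohol 9 may also rearrange during isolation, which would forfeit the regiodefined enolate. Fallback (neutral thermal variant), setting out from 9 and returning at 10: 9 is silylated (Me3SiCl, imidazole, CH2Cl2, 0 °C) to {[(1R,2R)-1-[(1E)-3,3-dimethoxyprop-1-en-1-yl]-2-[(1Z)-2,6-dimethyl-6-(triethylsilyloxy)hept-1-en-1-yl]cyclopropyl]oxy}trimethylsilane F5. Warming in toluene (80 °C) effects the concerted Cope rearrangement of this siloxy-divinylcyclopropane to {[(3S,4S)-3-(dimethoxymethyl)-4-methyl-4-[4-methyl-4-(triethylsilyloxy)pentyl]cyclohepta-1,5-dien-1-yl]oxy}trimethylsilane F6. MeLi (THF, 0 °C) cleaves the silyl enol ether to 10, which is alkylated as in step 4.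

Step 5. Conjugate addition of the amine catalyst to the hindered seven-membered enone may be slow while the enone/3-enone equilibrium lies only modestly on the conjugated side, so hydroxymethylation may stall; prolonged base also invites epimerisation at C7. Fallback (dienolate aldol instead of nucleophilic catalysis), setting out from 11 and returning at 13: LiN(SiMe3)2 (THF, −78 °C) removes the doubly activated C2–H of 11, and gaseous formaldehyde gives (5S,6S,7S)-6-(dimethoxymethyl)-2-(hydroxymethyl)-7-(2-methoxyprop-2-en-1-yl)-5-methyl-5-[4-methyl-4-(triethylsilyloxy)pentyl]cyclohept-3-en-1-one F7 (both C2 epimers). DBU then moves the double bond into conjugation to give 13.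

Step 6. Once both carbonyl groups are free, intramolecular aldol reaction between the aldehyde and the acetonyl ketone (a 1,5-relationship) and acid-induced epimerisation at C6 can compete with the hydrolysis. Fallback (unmask the aldehyde first, the ketone after it has been consumed), setting out from 13 and returning at 15: Et3SiOTf with 2,4,6-collidine (CH2Cl2, 0 °C), then water, cleaves the dimethyl acetal under non-acidic conditions, leaves the enol ether and silylates the primary alcohol, giving (1S,2S,7S)-7-(2-methoxyprop-2-en-1-yl)-2-methyl-2-[4-methyl-4-(triethylsilyloxy)pentyl]-6-oxo-5-[(triethylsilyloxy)methyl]cyclohept-4-ene-1-carbaldehyde F8. The conditions of step 7 give (5S,6S,7S)-7-(2-methoxyprop-2-en-1-yl)-5-methyl-5-[4-methyl-4-(triethylsilyloxy)pentyl]-6-[(E)-2-(4,4,5,5-tetramethyl-1,3,2-dioxaborolan-2-yl)ethenyl]-2-[(triethylsilyloxy)methyl]cyclohept-2-en-1-one F9, and dilute aqueous acid then frees the ketone and both alcohols to give 15.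

Step 8. Protodeboronation or sluggish C–O coupling in the presence of two free hydroxyl groups, or acyl transfer from the product to DMAP, may limit the conversion. Fallback (C=C bond formation instead of C–O coupling), setting out from 14 and returning at 17: the ylide from {[(3-methylbut-2-enoyl)oxy]methyl}triphenylphosphonium chloride F10 (KN(SiMe3)2, THF, −78 °C) undergoes a Wittig reaction with the aldehyde of 14 and gives 17 directly, at the price of an (E)/(Z) separation.

**Further compounds**

F1 | step 3 | methyl (2E)-3-[(4R,5R)-4,5-dimethyl-1,3-dioxolan-2-yl]prop-2-enoate | COC(=O)/C=C/C1O[C@H](C)[C@@H](C)O1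
F2 | step 3 | (1R,2R)-1-{(1E)-2-[(4R,5R)-4,5-dimethyl-1,3-dioxolan-2-yl]ethenyl}-2-[(1Z)-2,6-dimethyl-6-(triethylsilyloxy)hept-1-en-1-yl]cyclopropan-1-ol | O[C@@]1(/C=C/C2O[C@H](C)[C@@H](C)O2)C[C@@H]1/C=C(/C)CCCC(C)(C)O[Si](CC)(CC)CC
F3 | step 3 | (5S,6S,7S)-6-[(4R,5R)-4,5-dimethyl-1,3-dioxolan-2-yl]-7-(2-methoxyprop-2-en-1-yl)-5-methyl-5-[4-methyl-4-(triethylsilyloxy)pentyl]cyclohept-3-en-1-one | COC(=C)C[C@@H]1C(=O)CC=C[C@](C)(CCCC(C)(C)O[Si](CC)(CC)CC)[C@H]1C2O[C@H](C)[C@@H](C)O2
F4 | step 3 | (5S,6S,7S)-6-[(4R,5R)-4,5-dimethyl-1,3-dioxolan-2-yl]-2-(hydroxymethyl)-7-(2-methoxyprop-2-en-1-yl)-5-methyl-5-[4-methyl-4-(triethylsilyloxy)pentyl]cyclohept-2-en-1-one | COC(=C)C[C@@H]1C(=O)C(CO)=CC[C@](C)(CCCC(C)(C)O[Si](CC)(CC)CC)[C@H]1C2O[C@H](C)[C@@H](C)O2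
F5 | step 4 | {[(1R,2R)-1-[(1E)-3,3-dimethoxyprop-1-en-1-yl]-2-[(1Z)-2,6-dimethyl-6-(triethylsilyloxy)hept-1-en-1-yl]cyclopropyl]oxy}trimethylsilane | C[Si](C)(C)O[C@@]1(/C=C/C(OC)OC)C[C@@H]1/C=C(/C)CCCC(C)(C)O[Si](CC)(CC)CC
F6 | step 4 | {[(3S,4S)-3-(dimethoxymethyl)-4-methyl-4-[4-methyl-4-(triethylsilyloxy)pentyl]cyclohepta-1,5-dien-1-yl]oxy}trimethylsilane | C[Si](C)(C)OC1=C[C@H](C(OC)OC)[C@@](C)(CCCC(C)(C)O[Si](CC)(CC)CC)C=CC1
F7 | step 5 | (5S,6S,7S)-6-(dimethoxymethyl)-2-(hydroxymethyl)-7-(2-methoxyprop-2-en-1-yl)-5-methyl-5-[4-methyl-4-(triethylsilyloxy)pentyl]cyclohept-3-en-1-one (both C2 epimers) | COC(=C)C[C@@H]1C(=O)C(CO)C=C[C@](C)(CCCC(C)(C)O[Si](CC)(CC)CC)[C@H]1C(OC)OC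
F8 | step 6 | (1S,2S,7S)-7-(2-methoxyprop-2-en-1-yl)-2-methyl-2-[4-methyl-4-(triethylsilyloxy)pentyl]-6-oxo-5-[(triethylsilyloxy)methyl]cyclohept-4-ene-1-carbaldehyde | COC(=C)C[C@@H]1C(=O)C(CO[Si](CC)(CC)CC)=CC[C@](C)(CCCC(C)(C)O[Si](CC)(CC)CC)[C@H]1C=O
F9 | step 6 | (5S,6S,7S)-7-(2-methoxyprop-2-en-1-yl)-5-methyl-5-[4-methyl-4-(triethylsilyloxy)pentyl]-6-[(E)-2-(4,4,5,5-tetramethyl-1,3,2-dioxaborolan-2-yl)ethenyl]-2-[(triethylsilyloxy)methyl]cyclohept-2-en-1-one | COC(=C)C[C@@H]1C(=O)C(CO[Si](CC)(CC)CC)=CC[C@](C)(CCCC(C)(C)O[Si](CC)(CC)CC)[C@H]1/C=C/B2OC(C)(C)C(C)(C)O2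
F10 | step 8 | {[(3-methylbut-2-enoyl)oxy]methyl}triphenylphosphonium chloride | CC(C)=CC(=O)OC[P+](c1ccccc1)(c1ccccc1)c1ccccc1.[Cl-]
A1 | alternative 1 | (5S)-2-{[tert-butyl(dimethyl)silyl]oxymethyl}-5-methyl-5-[4-methyl-4-(triethylsilyloxy)pentyl]cyclohepta-2,6-dien-1-one | O=C1C(CO[Si](C)(C)C(C)(C)C)=CC[C@](C)(CCCC(C)(C)O[Si](CC)(CC)CC)C=C1
A2 | alternative 2 | methyl (3S,4S)-3-(dimethoxymethyl)-4-methyl-4-[4-methyl-4-(triethylsilyloxy)pentyl]cyclohepta-1,5-diene-1-carboxylate | COC(=O)C1=C[C@H](C(OC)OC)[C@@](C)(CCCC(C)(C)O[Si](CC)(CC)CC)C=CC1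
A3 | alternative 3 | (7R)-7-[(1Z)-2,6-dimethyl-6-(triethylsilyloxy)hept-1-en-1-yl]-5-methoxy-6,7-dihydrooxepin-2(3H)-one | O=C1CC=C(OC)C[C@@H](O1)/C=C(/C)CCCC(C)(C)O[Si](CC)(CC)CC
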